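## Retrosynthetic overview
1. The last bond made is the glycerol C1–O ether bond. It comes from catalytic enantioselective opening of an achiral oxetan-3-yl 4-silyloxybenzoate by (4E,6Z,8E)-dodeca-4,6,8-trien-1-ol. The same event frees the CH2OH and defines C2, and the aryl silyl ether is removed in the same flask.
2. The oxetanyl ester comes from a C–O bond between 4-hydroxybenzoic acid and oxetan-3-ol (Mitsunobu), with the phenol silylated in the same pot.
3. The trienol is cut at C5–C6 (Suzuki) and C7–C8 (alkenylalane coupling), both on (Z)-1,2-dichloroethene, which supplies the central Z alkene. The two E alkenes come from syn-hydrometalation of pent-4-yn-1-ol and pent-1-yne.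
4. No ring is formed. The arene and the oxetane are bought, and the oxetane is opened in the final step.

Assumption: the sense of induction of the new step cannot be known in advance, so the (R,R)-catalyst is written as giving the (S)-product and the equally accessible (S,S)-catalyst is used if the opposite is found.

Catalyst A (step 4) is a known complex and its preparation is not counted. It is the cyclic oligomeric cobalt salen triflate [Co(L)(OTf)]n with n = 2–6 and trivalent cobalt. L is the salen dianion from (R,R)-cyclohexane-1,2-diamine and 3-tert-butyl-5-hydroxysalicylaldehyde. Neighbouring units are joined through the 5-oxygens as heptanedioate diesters.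

## Route

Step 1
Reactants: 1 pent-1-yne; 2 (Z)-1,2-dichloroethene
Product: 4 (1Z,3E)-1-chlorohepta-1,3-diene, via alkenylalane 3 (not isolated)
Conditions: 1, i-Bu2AlH (1.0 equiv), hexane, sealed flask, 0 → 50 °C, 3 h; then 2 (4 equiv), Pd(PPh3)4 (4 mol%), THF, 23 °C, 12 h
Reagents that add atoms: none
Why: Syn-hydroalumination fixes the (E)-alkenyl–Al bond, and the Negishi-type Pd-catalysed alkenyl–alkenyl cross-coupling runs with retention at both partners, while the excess dichloride (more reactive towards zerovalent palladium than the chlorodiene product) ensures mono-substitution so that the Z alkene is carried over from 2.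

Step 2
Reactants: 5 pent-4-yn-1-ol; 4 (1Z,3E)-1-chlorohepta-1,3-diene
Product: 7 (4E,6Z,8E)-dodeca-4,6,8-trien-1-ol, via borylated alkenylboronate 6 (not isolated)
Conditions: 5 (1.2 equiv), pinacolborane (2.6 equiv), Cp2Zr(H)Cl (5 mol%), Et3N (10 mol%), neat, 60 °C, 16 h; then 4 (1.0 equiv), Pd(OAc)2 (3 mol%), SPhos (2-dicyclohexylphosphino-2',6'-dimethoxybiphenyl, 6 mol%), K3PO4 (3 equiv), degassed THF–H2O 5:1, 40 °C, 14 h, dark
Reagents that add atoms: none
Why: Zr-catalysed syn-hydroboration (the OH is masked in situ as its borate) gives the (E)-alkenylboronate, and the Suzuki–Miyaura coupling with a bulky electron-rich phosphine activates the alkenyl C–Cl bond at 40 °C with retention of both geometries, far below the temperature at which an E,Z,E-triene electrocyclises.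

Step 3
Reactants: 8 4-hydroxybenzoic acid; 9 oxetan-3-ol
Product: 11 oxetan-3-yl 4-[(tert-butyldimethylsilyl)oxy]benzoate, via phenol ester 10 (not isolated)
Conditions: 8 (1.15 equiv), 9 (1.0 equiv), PPh3 (1.2 equiv), DIAD (1.2 equiv), THF, 0 °C → 23 °C, 12 h; then imidazole (3 equiv), TBSCl (1.6 equiv), 23 °C, 3 h
Reagents that add atoms: tert-butyldimethylsilyl chloride (TBSCl), CC(C)(C)[Si](C)(C)Cl
Why: Mitsunobu esterification selects the carboxylic acid (pKa about 4.5) over the phenol (pKa about 9), uses no acid that could open the oxetane and creates no stereocentre because C3 is achiral, and the standard imidazole-promoted silylation in the same flask caps the phenol so that it cannot act as the nucleophile in step 4 and makes the product easy to separate from Ph3PO.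

Step 4
Reactants: 7 (4E,6Z,8E)-dodeca-4,6,8-trien-1-ol; 11 oxetan-3-yl 4-[(tert-butyldimethylsilyl)oxy]benzoate
Product: 13 (2S)-1-[(4E,6Z,8E)-dodeca-4,6,8-trien-1-yloxy]-3-hydroxypropan-2-yl 4-hydroxybenzoate, via silyl ether 12 (not isolated)
Conditions: 11 (1.0 equiv), 7 (1.3 equiv, excess recovered), catalyst A [Co(L)(OTf)]n (2 mol% Co), 3 Å MS, MeCN (3 M), 23 °C, 48 h, Ar, dark; then THF, Bu4NF–AcOH 1:1 (1.2 equiv), 0 °C, 30 min; pH 6 buffer work-up, boric-acid-impregnated silica
Reagents that add atoms: none
Why: Proposed new method: intermolecular enantioselective alcoholysis of a prochiral 3-acyloxyoxetane under cooperative bimetallic catalysis, in which one trivalent cobalt centre of the oligomer binds the oxetane oxygen as a Lewis acid while a neighbouring centre carries 7 as a cobalt alkoxide and delivers it anti (SN2) to only one of the two enantiotopic CH2 groups held in the stepped salen pocket, so that the ether C–O bond, the free CH2OH and the (S)-centre at C2 (whose own bonds are never touched) arise in one event, the two-metal pathway favouring the external alkoxide over participation of the weakly nucleophilic ester carbonyl and the near-neutral medium sparing the triene; the closest known reaction types are the opening of oxetanes by tethered alcohols and the kinetic resolution of terminal epoxides with primary alcohols by the same catalyst family, and the buffered fluoride that follows is a standard desilylation that cleaves only the aryl silyl ether at a pH where acyl migration from O2 to O3 is slow.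

## Compound list
1 | pent-1-yne | CCCC#C | starting material
2 | (Z)-1,2-dichloroethene | Cl/C=C\Cl | starting material
3 | (E)-diisobutyl(pent-1-en-1-yl)alane | CCC/C=C/[Al](CC(C)C)CC(C)C | intermediate (not isolated)
4 | (1Z,3E)-1-chlorohepta-1,3-diene | CCC/C=C/C=C\Cl | intermediate
5 | pent-4-yn-1-ol | OCCCC#C | starting material
6 | 2-[(1E)-5-(4,4,5,5-tetramethyl-1,3,2-dioxaborolan-2-yloxy)pent-1-en-1-yl]-4,4,5,5-tetramethyl-1,3,2-dioxaborolane | CC1(C)OB(OCCC/C=C/B2OC(C)(C)C(C)(C)O2)OC1(C)C | intermediate (not isolated)
7 | (4E,6Z,8E)-dodeca-4,6,8-trien-1-ol | CCC/C=C/C=C\C=C\CCCO | intermediate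
8 | 4-hydroxybenzoic acid | OC(=O)c1ccc(O)cc1 | starting material
9 | oxetan-3-ol | OC1COC1 | starting material
10 | oxetan-3-yl 4-hydroxybenzoate | O=C(OC1COC1)c1ccc(O)cc1 | intermediate (not isolated)
11 | oxetan-3-yl 4-[(tert-butyldimethylsilyl)oxy]benzoate | CC(C)(C)[Si](C)(C)Oc1ccc(cc1)C(=O)OC1COC1 | intermediate
12 | (2S)-1-[(4E,6Z,8E)-dodeca-4,6,8-trien-1-yloxy]-3-hydroxypropan-2-yl 4-[(tert-butyldimethylsilyl)oxy]benzoate | CCC/C=C/C=C\C=C\CCCOC[C@H](CO)OC(=O)c1ccc(O[Si](C)(C)C(C)(C)C)cc1 | intermediate (not isolated)
13 | (2S)-1-[(4E,6Z,8E)-dodeca-4,6,8-trien-1-yloxy]-3-hydroxypropan-2-yl 4-hydroxybenzoate | CCC/C=C/C=C\C=C\CCCOC[C@H](CO)OC(=O)c1ccc(O)cc1 | target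

## Step count and risks
Total step count: 4.
Longest linear sequence: 3 (steps 1, 2 and 4).

**Most likely to fail: step 4, the proposed new reaction.**
- Oxetanes open far more slowly than epoxides.
- The 3-acyloxy group lowers the Lewis basicity of the ring oxygen.
- The ester carbonyl could participate, giving a 1,3-dioxolan-2-ylium ion or an orthoester that yields no ether and erases the desymmetrisation.
- The primary alcohol of the product could compete as nucleophile.
- The ee is unproven.

The fallback uses known chemistry, takes the stereocentre from the chiral pool, sets out from 7 and comes back at 13. Compound 7 is added to the CH2 terminus of commercial tert-butyldimethylsilyl (S)-glycidyl ether. This uses the established cobalt-salen-catalysed alcoholysis of terminal epoxides (matched enantiomer of [Co(L)(OTf)]n, MeCN, 23 °C). The product is (2S)-1-[(tert-butyldimethylsilyl)oxy]-3-[(4E,6Z,8E)-dodeca-4,6,8-trien-1-yloxy]propan-2-ol F1. Mitsunobu esterification of F1 with 8 (PPh3, DIAD, toluene, 0 °C → 23 °C) places the benzoate on C2 with clean inversion and without phenol protection. This gives (2R)-1-[(tert-butyldimethylsilyl)oxy]-3-[(4E,6Z,8E)-dodeca-4,6,8-trien-1-yloxy]propan-2-yl 4-hydroxybenzoate F2. Bu4NF–AcOH (THF, 0 °C → 23 °C) then removes the primary silyl ether to give 13.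

**Second: step 2.**
- The free OH may make the hydroboration incomplete.
- The alkenylboronate may protodeboronate.
- The alkenylpalladium intermediate may leak some Z to E geometry.

The fallback sets the Z alkene by alkyne semi-reduction instead of stereoretentive coupling. It sets out from 4 and 5 and comes back at 7. Anti-elimination of HCl from 4 (LiN(i-Pr)2, THF, −78 → 0 °C) gives (E)-hept-3-en-1-yne F3. Hydrozirconation–iodination of 5 (Cp2Zr(H)Cl 2.2 equiv, THF, then I2) gives (E)-5-iodopent-4-en-1-ol F4. Sonogashira coupling of the two (PdCl2(PPh3)2, CuI, Et3N, 23 °C) gives (4E,8E)-dodeca-4,8-dien-6-yn-1-ol F5. Zinc dust activated with Cu(OAc)2 and AgNO3 (MeOH–H2O, 23–40 °C) reduces only the conjugated alkyne, cis, to 7.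

**Third: step 3.** Displacement at C3 of a four-membered ring is slow. Anhydride formation or reactions of the phenol could therefore take over in the Mitsunobu stage.

The fallback replaces substitution at the oxetane carbon by acyl transfer onto the oxetanol oxygen. It sets out from 8 and comes back at 11. Compound 8 is bis-silylated (TBSCl 2.2 equiv, imidazole, DMF) to tert-butyldimethylsilyl 4-[(tert-butyldimethylsilyl)oxy]benzoate F6. The silyl ester alone is hydrolysed (K2CO3, MeOH–THF–H2O, then citric acid) to 4-[(tert-butyldimethylsilyl)oxy]benzoic acid F7. Steglich-type coupling with 9 (EDC·HCl, DMAP, CH2Cl2, 23 °C) then gives 11.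

## Further compounds
F1 | step 4 | (2S)-1-[(tert-butyldimethylsilyl)oxy]-3-[(4E,6Z,8E)-dodeca-4,6,8-trien-1-yloxy]propan-2-ol | CCC/C=C/C=C\C=C\CCCOC[C@@H](CO[Si](C)(C)C(C)(C)C)O
F2 | step 4 | (2R)-1-[(tert-butyldimethylsilyl)oxy]-3-[(4E,6Z,8E)-dodeca-4,6,8-trien-1-yloxy]propan-2-yl 4-hydroxybenzoate | CCC/C=C/C=C\C=C\CCCOC[C@H](CO[Si](C)(C)C(C)(C)C)OC(=O)c1ccc(O)cc1
F3 | step 2 | (E)-hept-3-en-1-yne | CCC/C=C/C#C
F4 | step 2 | (E)-5-iodopent-4-en-1-ol | OCCC/C=C/I
F5 | step 2 | (4E,8E)-dodeca-4,8-dien-6-yn-1-ol | CCC/C=C/C#C/C=C/CCCO
F6 | step 3 | tert-butyldimethylsilyl 4-[(tert-butyldimethylsilyl)oxy]benzoate | CC(C)(C)[Si](C)(C)Oc1ccc(cc1)C(=O)O[Si](C)(C)C(C)(C)C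
F7 | step 3 | 4-[(tert-butyldimethylsilyl)oxy]benzoic acid | CC(C)(C)[Si](C)(C)Oc1ccc(cc1)C(=O)O
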